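**Plan**
- Retrosynthesis: the 4'-O–benzyl bond is cut last. C5–OMe and O1–C8a are then both traced back to C–H bonds ortho to the C4 carbonyl of a syringyl ketone. Finally C3–C4 (C-acylation of an α-methoxy ketone) and C2–C1' (Weinreb ketone synthesis) are cut.
- Forward: the B-ring ketone and acetylsyringoyl chloride are joined to a 2-methoxy-1,3-diketone, with ring A coming intact from syringic acid. Ring C is closed onto ring A (O1–C8a), C5–H becomes C5–OMe, and the benzyl group is removed.
- Enabling feature: the free 7-OH lies between 6-OMe and 8-OMe and para to C4a, so ring A is a 4-acyl-2,6-dimethoxyphenol. PhI(OAc)2/MeOH turns such a phenol into an o-quinone monoketal in which the ring CH ortho to the acyl group (future C8a, later C5) is a dienone terminus and β to the C4 ketone.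
- An O-nucleophile adds there and loss of methanol re-aromatizes the ring, returning the 7-OH. The same handle is therefore used twice, and O7 needs no protecting group.
- Stereochemistry: the target has no stereogenic element; the sp3 centers of the transient adducts vanish on aromatization.

Key step: step 5

Remark: the target SMILES contains no stereocenter, so "single enantiomer" has no bearing; the structure is taken as drawn, 7,4'-dihydroxy-3,5,6,8-tetramethoxyflavone. The CH(OMe) center of compounds 8–10 is racemic and enolizable and is destroyed in step 5.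

**Step 1**
Reactants: 1 1-(benzyloxy)-4-bromobenzene; 2 N,2-dimethoxy-N-methylacetamide
Product: 4 1-[4-(benzyloxy)phenyl]-2-methoxyethan-1-one, via arylmagnesium bromide 3 (not isolated)
Conditions: Mg, I2 (cat.), THF, reflux; then 2, THF, 0 °C → rt; 1 M HCl
Reagents that add atoms: none
Why: Grignard formation followed by Weinreb ketone synthesis, in which the chelated tetrahedral magnesium intermediate should prevent over-addition.

**Step 2**
Reactants: 5 syringic acid (4-hydroxy-3,5-dimethoxybenzoic acid)
Product: 6 4-acetoxy-3,5-dimethoxybenzoic acid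
Conditions: Ac2O, pyridine, DMAP (cat.), 0 °C → rt; aq. HCl work-up
Reagents that add atoms: acetic anhydride CC(=O)OC(C)=O
Why: O-acetylation of the hindered phenol under nucleophilic catalysis; any mixed anhydride at the carboxyl group is hydrolyzed on work-up.

**Step 3**
Reactants: 6 4-acetoxy-3,5-dimethoxybenzoic acid
Product: 7 4-acetoxy-3,5-dimethoxybenzoyl chloride
Conditions: (COCl)2, DMF (cat.), CH2Cl2, 0 °C → rt
Reagents that add atoms: oxalyl chloride O=C(Cl)C(Cl)=O
Why: Vilsmeier-type activation of the acid under neutral conditions that the aryl acetate tolerates.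

**Step 4**
Reactants: 4 1-[4-(benzyloxy)phenyl]-2-methoxyethan-1-one; 7 4-acetoxy-3,5-dimethoxybenzoyl chloride
Product: 9 1-[4-(benzyloxy)phenyl]-3-(4-hydroxy-3,5-dimethoxyphenyl)-2-methoxypropane-1,3-dione, via diketone acetate 8 (not isolated)
Conditions: MgBr2·OEt2, i-Pr2NEt, CH2Cl2, 0 °C → rt; aqueous wash; crude 8, K2CO3, MeOH, 0 °C; 1 M HCl
Reagents that add atoms: none
Why: Claisen-type C-acylation by soft enolization, in which the α-methoxy ketone forms a chelated magnesium enolate that should be acylated on carbon; the aryl acetate is then removed by methanolysis while the diketone is protected as its enolate.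

**Step 5**
Reactants: 9 1-[4-(benzyloxy)phenyl]-3-(4-hydroxy-3,5-dimethoxyphenyl)-2-methoxypropane-1,3-dione
Product: 12 2-[4-(benzyloxy)phenyl]-7-hydroxy-3,6,8-trimethoxy-4H-chromen-4-one, via o-quinone monoketal 10 (not isolated), via dihydrochromenone adduct 11 (not isolated)
Conditions: PhI(OAc)2 (1.05 equiv), MeOH/CH2Cl2 (1:4), −20 → 0 °C; then CSA (0.2 equiv), 0 °C → rt
Reagents that add atoms: methanol CO (its methoxy group enters the ketal carbon of 10; one of the two ketal methoxy groups is kept as the 8-OMe of 12)
Why: Proposed new method: PhI(OAc)2 engages the only free phenol (O7; the B-ring oxygen is benzylated) and methanol attacks ipso at a methoxy-bearing ortho carbon, which is the established oxidative dearomatization of 2-methoxyphenols to masked o-benzoquinones and gives 10. In 10 the ring CH next to the ketal (future C8a) is the δ-terminus of the ring dienone and also β to the side-chain C4 ketone, so under acid catalysis the enol oxygen of the 1,3-diketone should add to it in a 6-endo-trig oxa-conjugate (1,6-) addition that closes the pyrone ring (O1–C8a) and gives dienol 11. Ionization of the C8 ketal of 11 gives an arenium ion that loses H-8a, so methanol is expelled and the 7-OH phenol is returned in 12; overall a C–H bond ortho to the ketone is replaced by the C–O1 bond. The closest known reaction types are the conjugate addition–aromatization of indoles, thiols and amines with masked o-benzoquinones and the SNAr ring closure of 1-(2-haloaryl)-1,3-diketones to flavones, the difference being that the leaving group is created here by oxidation of the ring. No stereocenter survives (C8a of 11 becomes planar), and regioselectivity needs no control because the two CH positions of the syringyl ring are equivalent and either closure leads to 12. The selectivity that is needed, capture by the tethered enol before solvent methanol, should be secured by consuming the oxidant at low temperature before the acid is added and by using methanol only as a co-solvent.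

**Step 6**
Reactants: 12 2-[4-(benzyloxy)phenyl]-7-hydroxy-3,6,8-trimethoxy-4H-chromen-4-one
Product: 15 2-[4-(benzyloxy)phenyl]-7-hydroxy-3,5,6,8-tetramethoxy-4H-chromen-4-one, via chromenedione monoketal 13 (not isolated), via methanol adduct 14 (not isolated)
Conditions: PhI(OAc)2 (1.05 equiv), MeOH, 0 °C; then CSA (0.3 equiv), 0 → 40 °C
Reagents that add atoms: methanol CO
Why: Proposed new method: the same phenol handle is used again, PhI(OAc)2/MeOH converting 12 into monoketal 13 (ketalization at C6 shown; the C8 isomer would converge on the same product), whose C5–H carbon is the terminus of the O=C7–C8=C8a–C4a=C5 dienone and β to the pyrone C4=O, so that acid-catalyzed conjugate addition of methanol should give 14 and ionization of the C6 ketal with loss of H-5 (net loss of methanol) should re-aromatize to 15; the closest known reaction types are the acid-catalyzed addition of methanol to quinone monoketals to give methoxyphenols and the conjugate addition–aromatization of heteronucleophiles with masked o-benzoquinones, and over-oxidation of the more electron-rich product should be avoided because the oxidant is consumed before 15 forms.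

**Step 7**
Reactants: 15 2-[4-(benzyloxy)phenyl]-7-hydroxy-3,5,6,8-tetramethoxy-4H-chromen-4-one
Product: 16 7-hydroxy-2-(4-hydroxyphenyl)-3,5,6,8-tetramethoxy-4H-chromen-4-one
Conditions: H2 (1 atm), 10% Pd/C, EtOAc/MeOH, rt
Reagents that add atoms: none
Why: hydrogenolysis of the benzyl aryl ether, under which the tetrasubstituted C2=C3 bond of the flavone and the aryl methyl ethers should be inert.

**Compound list**
1 | 1-(benzyloxy)-4-bromobenzene | Brc1ccc(OCc2ccccc2)cc1 | starting material
2 | N,2-dimethoxy-N-methylacetamide | COCC(=O)N(C)OC | starting material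
3 | [4-(benzyloxy)phenyl]magnesium bromide | Br[Mg]c1ccc(OCc2ccccc2)cc1 | intermediate (not isolated)
4 | 1-[4-(benzyloxy)phenyl]-2-methoxyethan-1-one | COCC(=O)c1ccc(OCc2ccccc2)cc1 | intermediate
5 | syringic acid (4-hydroxy-3,5-dimethoxybenzoic acid) | COc1cc(C(=O)O)cc(OC)c1O | starting material
6 | 4-acetoxy-3,5-dimethoxybenzoic acid | COc1cc(C(=O)O)cc(OC)c1OC(C)=O | intermediate
7 | 4-acetoxy-3,5-dimethoxybenzoyl chloride | COc1cc(C(Cl)=O)cc(OC)c1OC(C)=O | intermediate
8 | 4-{3-[4-(benzyloxy)phenyl]-2-methoxy-3-oxopropanoyl}-2,6-dimethoxyphenyl acetate (racemic) | COC(C(=O)c1ccc(OCc2ccccc2)cc1)C(=O)c1cc(OC)c(OC(C)=O)c(OC)c1 | intermediate (not isolated)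
9 | 1-[4-(benzyloxy)phenyl]-3-(4-hydroxy-3,5-dimethoxyphenyl)-2-methoxypropane-1,3-dione (racemic) | COC(C(=O)c1ccc(OCc2ccccc2)cc1)C(=O)c1cc(OC)c(O)c(OC)c1 | intermediate
10 | 1-[4-(benzyloxy)phenyl]-2-methoxy-3-(3,3,5-trimethoxy-4-oxocyclohexa-1,5-dien-1-yl)propane-1,3-dione (racemic) | COC(C(=O)c1ccc(OCc2ccccc2)cc1)C(=O)C1=CC(OC)(OC)C(=O)C(OC)=C1 | intermediate (not isolated)
11 | 2-[4-(benzyloxy)phenyl]-7-hydroxy-3,6,8,8-tetramethoxy-8,8a-dihydro-4H-chromen-4-one (racemic) | COC1=C(c2ccc(OCc3ccccc3)cc2)OC2C(=CC(OC)=C(O)C2(OC)OC)C1=O | intermediate (not isolated)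
12 | 2-[4-(benzyloxy)phenyl]-7-hydroxy-3,6,8-trimethoxy-4H-chromen-4-one | COc1c(-c2ccc(OCc3ccccc3)cc2)oc2c(OC)c(O)c(OC)cc2c1=O | intermediate
13 | 2-[4-(benzyloxy)phenyl]-3,6,6,8-tetramethoxy-4H-chromene-4,7(6H)-dione | COC1=C(c2ccc(OCc3ccccc3)cc2)OC2=C(OC)C(=O)C(OC)(OC)C=C2C1=O | intermediate (not isolated)
14 | 2-[4-(benzyloxy)phenyl]-7-hydroxy-3,5,6,6,8-pentamethoxy-5,6-dihydro-4H-chromen-4-one (racemic) | COC1=C(c2ccc(OCc3ccccc3)cc2)OC2=C(C(OC)C(OC)(OC)C(O)=C2OC)C1=O | intermediate (not isolated)
15 | 2-[4-(benzyloxy)phenyl]-7-hydroxy-3,5,6,8-tetramethoxy-4H-chromen-4-one | COc1c(-c2ccc(OCc3ccccc3)cc2)oc2c(OC)c(O)c(OC)c(OC)c2c1=O | intermediate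
16 | 7-hydroxy-2-(4-hydroxyphenyl)-3,5,6,8-tetramethoxy-4H-chromen-4-one | COc1c(O)c(OC)c2oc(-c3ccc(O)cc3)c(OC)c(=O)c2c1OC | target

**Step count and risks**
Total step count: 7. Longest linear sequence: 6 steps (5 → 6 → 7 → 9 → 12 → 15 → 16).

The three steps most likely to fail are steps 5, 6 and 4.

Step 5. The dienone 10 may be consumed by Diels–Alder dimerization or by capture of solvent or water before the tethered enol oxygen adds, or the adduct may revert instead of losing methanol. The fallback places the leaving group by halogenation instead of oxidation and uses known chemistry throughout. It sets out from 6: bromination with NBS in MeCN (the two free ring positions are equivalent) would give 4-acetoxy-2-bromo-3,5-dimethoxybenzoic acid F1, and (COCl)2 with catalytic DMF would give 4-acetoxy-2-bromo-3,5-dimethoxybenzoyl chloride F2. Soft-enolization acylation of 4 under the conditions of step 4 would give 4-{3-[4-(benzyloxy)phenyl]-2-methoxy-3-oxopropanoyl}-3-bromo-2,6-dimethoxyphenyl acetate F3 (not isolated), and methanolysis would give 1-[4-(benzyloxy)phenyl]-3-(2-bromo-4-hydroxy-3,5-dimethoxyphenyl)-2-methoxypropane-1,3-dione F4. Copper-catalyzed intramolecular O-arylation of the diketone (CuI, 1,10-phenanthroline, K2CO3, DMF, 100 °C; Ullmann-type chromone closure) would then come back to the route at 12.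

Step 6. The monoketal 13 may be hydrolyzed to the o-quinone, may not take up methanol at the hindered C5 (peri to C4=O and next to the ketal), or may be reduced back to 12 on work-up. The fallback replaces the oxidative methoxylation by halogenation and copper-mediated substitution, all known reaction types. It sets out from 12: O-benzylation (BnBr, K2CO3, DMF) would give 7-(benzyloxy)-2-[4-(benzyloxy)phenyl]-3,6,8-trimethoxy-4H-chromen-4-one F5. Electrophilic bromination at the only free A-ring position, which is ortho and para to methoxy groups (NBS, MeCN), would give 7-(benzyloxy)-2-[4-(benzyloxy)phenyl]-5-bromo-3,6,8-trimethoxy-4H-chromen-4-one F6. Ullmann-type methoxylation (NaOMe, CuBr cat., MeOH/DMF, 100 °C) would give 7-(benzyloxy)-2-[4-(benzyloxy)phenyl]-3,5,6,8-tetramethoxy-4H-chromen-4-one F7. Hydrogenolysis of both benzyl ethers under the conditions of step 7 would come back to the route at 16.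

Step 4. The magnesium enolate may be acylated on oxygen to give an enol ester, the product enolate may be acylated a second time, or acetyl transfer from the aryl acetate may interfere. The fallback forms the C3–C4 bond at the alcohol oxidation level and then oxidizes. It sets out from 7 and 4: partial reduction of 7 (LiAlH(Ot-Bu)3, THF, −78 °C) would give 4-formyl-2,6-dimethoxyphenyl acetate F8. Aldol addition of the lithium enolate of 4 (LDA, THF, −78 °C) would give 4-{3-[4-(benzyloxy)phenyl]-1-hydroxy-2-methoxy-3-oxopropyl}-2,6-dimethoxyphenyl acetate F9 as a mixture of diastereomers. Oxidation with Dess–Martin periodinane (CH2Cl2, rt) would come back to the route at 8, which is methanolyzed as in step 4.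

**Further compounds**
F1 | step 5 | 4-acetoxy-2-bromo-3,5-dimethoxybenzoic acid | COc1cc(C(=O)O)c(Br)c(OC)c1OC(C)=O
F2 | step 5 | 4-acetoxy-2-bromo-3,5-dimethoxybenzoyl chloride | COc1cc(C(Cl)=O)c(Br)c(OC)c1OC(C)=O
F3 | step 5 | 4-{3-[4-(benzyloxy)phenyl]-2-methoxy-3-oxopropanoyl}-3-bromo-2,6-dimethoxyphenyl acetate (racemic) | COC(C(=O)c1ccc(OCc2ccccc2)cc1)C(=O)c1cc(OC)c(OC(C)=O)c(OC)c1Br
F4 | step 5 | 1-[4-(benzyloxy)phenyl]-3-(2-bromo-4-hydroxy-3,5-dimethoxyphenyl)-2-methoxypropane-1,3-dione (racemic) | COC(C(=O)c1ccc(OCc2ccccc2)cc1)C(=O)c1cc(OC)c(O)c(OC)c1Br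
F5 | step 6 | 7-(benzyloxy)-2-[4-(benzyloxy)phenyl]-3,6,8-trimethoxy-4H-chromen-4-one | COc1c(-c2ccc(OCc3ccccc3)cc2)oc2c(OC)c(OCc3ccccc3)c(OC)cc2c1=O
F6 | step 6 | 7-(benzyloxy)-2-[4-(benzyloxy)phenyl]-5-bromo-3,6,8-trimethoxy-4H-chromen-4-one | COc1c(-c2ccc(OCc3ccccc3)cc2)oc2c(OC)c(OCc3ccccc3)c(OC)c(Br)c2c1=O
F7 | step 6 | 7-(benzyloxy)-2-[4-(benzyloxy)phenyl]-3,5,6,8-tetramethoxy-4H-chromen-4-one | COc1c(-c2ccc(OCc3ccccc3)cc2)oc2c(OC)c(OCc3ccccc3)c(OC)c(OC)c2c1=O
F8 | step 4 | 4-formyl-2,6-dimethoxyphenyl acetate | COc1cc(C=O)cc(OC)c1OC(C)=O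
F9 | step 4 | 4-{3-[4-(benzyloxy)phenyl]-1-hydroxy-2-methoxy-3-oxopropyl}-2,6-dimethoxyphenyl acetate (racemic, mixture of diastereomers) | COC(C(O)c1cc(OC)c(OC(C)=O)c(OC)c1)C(=O)c1ccc(OCc2ccccc2)cc1
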